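**Retrosynthetic overview**
1. Ring C is closed last by forming the O1–C2 bond from a 2'-hydroxychalcone. The same operation removes two hydrogens and the 5-O-methyl group, because I2 generates HI and HI frees the 5-OH.
2. The chalcone is cut at Cα=Cβ (Claisen–Schmidt) into a purchased, fully oxygenated ring A acetophenone and a ring B aldehyde.
3. The ring B aldehyde is cut at its C3–O bond. It comes from 2,4,5-trimethoxybenzaldehyde by deprotonation between the two methoxy groups, borate formation and peroxide oxidation.
4. Rings A and B are bought as arenes. Ring C is the only ring formed, and no separate protecting-group step is used.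

Assumption: the target has no stereocentre and no stable stereoaxis, so it is achiral and no enantiomer has to be chosen; 6-hydroxy-2,3,4-trimethoxyacetophenone is taken as a purchased catalogue compound.

**Step 1**
Reactants: 1 2,4,5-trimethoxybenzaldehyde
Product: 5 3-hydroxy-2,4,5-trimethoxybenzaldehyde, via lithium amino alkoxide 2 (not isolated), via aryllithium 3 (not isolated), via lithium arylborate 4 (not isolated)
Conditions: 1-methylpiperazine (1.2 equiv), n-BuLi (1.15 equiv), THF, −20 °C, then 1; n-BuLi (2.0 equiv), −20 → 0 °C, 3 h; B(OMe)3 (4 equiv), −78 °C → rt; AcOH, 30% H2O2, 0 °C, 30 min; aq. NaHSO3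
Reagents that add atoms: hydrogen peroxide, OO
Why: This is directed ortho-metalation of an aldehyde masked in situ as its α-amino alkoxide, in which the bulky, weakly directing piperazide adduct lets n-BuLi remove the most acidic ring proton, H-3 between two methoxy groups (the site lithiated in 1,2,4-trimethoxybenzene), and borylation followed by peroxide-induced boron-to-oxygen aryl migration converts C–Li into C–OH faster than the released aldehyde (no ortho or para OH, so not a Dakin substrate) is attacked, while the racemic carbinolamine carbon of 2–4 is lost on work-up.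

**Step 2**
Reactants: 5 3-hydroxy-2,4,5-trimethoxybenzaldehyde; 6 6-hydroxy-2,3,4-trimethoxyacetophenone
Product: 7 (E)-1-(6-hydroxy-2,3,4-trimethoxyphenyl)-3-(3-hydroxy-2,4,5-trimethoxyphenyl)prop-2-en-1-one
Conditions: KOH (50% aq., 10 equiv), EtOH, Ar, rt → 40 °C, 36 h; 1 M HCl to pH 3, 0 °C
Reagents that add atoms: none
Why: This is a Claisen–Schmidt condensation (aldol addition, then E1cB loss of water) that gives the E-enone under thermodynamic control, and the free 3-OH is tolerated because it is meta to the formyl group, so its phenoxide does not conjugate with the carbonyl; no stereocentre is formed.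

**Step 3**
Reactants: 7 (E)-1-(6-hydroxy-2,3,4-trimethoxyphenyl)-3-(3-hydroxy-2,4,5-trimethoxyphenyl)prop-2-en-1-one
Product: 11 psiadiarabicin (5,3'-dihydroxy-6,7,2',4',5'-pentamethoxyflavone), via flavanone 8 (not isolated), via 3-iodoflavanone 9 (not isolated), via 5-O-methylflavone 10 (not isolated)
Conditions: I2 (1.5 equiv), anhydrous AcOH (0.1 M), Ar, sealed tube, 100 °C, 12 h; aq. Na2S2O3
Reagents that add atoms: none
Why: Proposed new method: a base-free iodine dehydrogenative oxa-cyclisation whose HI by-product is kept and used as the deprotecting reagent, in which I2 and trace HI catalyse 6-endo oxa-Michael attack of the 2'-OH on the enone (O1–C2 bond, ring C) to give racemic 8, the enol of 8 is iodinated to 9, 9 loses HI because the product is the aromatic 4-pyrone formed as the O-protonated iodide of 10, and in that contact ion pair the proton bridges C4=O and the twisted peri 5-OMe so that iodide removes exactly this methyl by SN2 (as MeI) to leave the hydrogen-bonded 5-OH; with no base or DMSO to destroy HI the oxidation supplies the acid the cleavage needs, HI consumption pulls the reversible α-iodination forward, HI reverses any iodination of the electron-rich rings, the absence of water blocks Wessely–Moser ring opening, and the C2/C3 stereocentres of 8 and 9 are erased on aromatisation; the closest known reaction types are I2/DMSO and I2/KOAc–AcOH oxidation of 2'-hydroxychalcones or flavanones to flavones, base-free I2 aromatisation of cyclohexenones, and HBr–AcOH or HI–AcOH cleavage of the 5-methoxy group of flavones.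

**Compound list**
1 | 2,4,5-trimethoxybenzaldehyde | COc1cc(OC)c(OC)cc1C=O | starting material
2 | lithium (4-methylpiperazin-1-yl)(2,4,5-trimethoxyphenyl)methanolate (racemic, not isolated) | [Li+].[O-]C(N1CCN(C)CC1)c1cc(OC)c(OC)cc1OC | intermediate
3 | C3-lithiated derivative of 2 (racemic, not isolated) | [Li+].[Li]c1c(OC)c(OC)cc(C([O-])N2CCN(C)CC2)c1OC | intermediate
4 | dilithium aryl(trimethoxy)borate derived from 3 (racemic, not isolated) | [Li+].[Li+].CO[B-](OC)(OC)c1c(OC)c(OC)cc(C([O-])N2CCN(C)CC2)c1OC | intermediate
5 | 3-hydroxy-2,4,5-trimethoxybenzaldehyde | COc1cc(C=O)c(OC)c(O)c1OC | intermediate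
6 | 6-hydroxy-2,3,4-trimethoxyacetophenone | CC(=O)c1c(O)cc(OC)c(OC)c1OC | starting material
7 | (E)-1-(6-hydroxy-2,3,4-trimethoxyphenyl)-3-(3-hydroxy-2,4,5-trimethoxyphenyl)prop-2-en-1-one | COc1cc(O)c(C(=O)/C=C/c2cc(OC)c(OC)c(O)c2OC)c(OC)c1OC | intermediate
8 | 2-(3-hydroxy-2,4,5-trimethoxyphenyl)-5,6,7-trimethoxychroman-4-one (racemic, not isolated) | COc1cc2OC(CC(=O)c2c(OC)c1OC)c1cc(OC)c(OC)c(O)c1OC | intermediate
9 | 2-(3-hydroxy-2,4,5-trimethoxyphenyl)-3-iodo-5,6,7-trimethoxychroman-4-one (racemic, C3 epimers, not isolated) | COc1cc2OC(C(I)C(=O)c2c(OC)c1OC)c1cc(OC)c(OC)c(O)c1OC | intermediate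
10 | 2-(3-hydroxy-2,4,5-trimethoxyphenyl)-5,6,7-trimethoxy-4H-chromen-4-one (3'-hydroxy-5,6,7,2',4',5'-hexamethoxyflavone, not isolated) | COc1cc2oc(cc(=O)c2c(OC)c1OC)-c1cc(OC)c(OC)c(O)c1OC | intermediate
11 | psiadiarabicin, 5-hydroxy-2-(3-hydroxy-2,4,5-trimethoxyphenyl)-6,7-dimethoxy-4H-chromen-4-one (achiral) | COc1cc(-c2cc(=O)c3c(O)c(OC)c(OC)cc3o2)c(OC)c(O)c1OC | target

**Totals**
Total step count: 3. Longest linear sequence: 3 (1 → 5 → 7 → 11).

**Steps most likely to fail**

**Step 3 (the proposed new step).**
- Risks:
  - Without a base, loss of HI from 9 may be slow.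
  - Triiodide formation may stall the oxidation.
  - HI may also attack the 6-, 2'- or 4'-OMe groups.
  - HI may cleave the 6'-OMe of 7 before ring closure, which would open a path to the 7,8-dimethoxy isomer.
- Fallback (known chemistry) sets out from 7 and comes back at 11. Compound 7 is heated with catalytic I2 (10 mol %) in DMSO at 130 °C, the standard oxidative cyclisation in which DMSO re-oxidises HI. The flavone 10 is now isolated. Treatment with BCl3 (3 equiv, one taken up by the 3'-OH) in CH2Cl2 at −78 → 0 °C, followed by aqueous work-up, cleaves only the methoxy group chelated to C4=O and gives 11. This costs one extra step and makes no compound outside the list (F0).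

**Step 1.**
- Risks:
  - Lithiation may compete at C6, between the 5-OMe and the masked formyl group.
  - The 2,6-dialkoxyaryl borate may protodeboronate.
  - The released aldehyde may be partly oxidised.
- Fallback carries over no numbered compound. A commercial arene takes the place of 1, and the sequence comes back at 5. The C–O bond is made first on the carbonyl-free arene, and the formyl group is added afterwards by electrophilic substitution.
  - 1,2,4-trimethoxybenzene F1 is lithiated with n-BuLi in THF at 0 °C at its known site between the 2- and 4-methoxy groups. Quenching with B(OMe)3 and oxidation with H2O2/NaOH gives 2,3,6-trimethoxyphenol F2.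
  - Ac2O/pyridine gives 2,3,6-trimethoxyphenyl acetate F3. Its ester oxygen is a much weaker para donor than methoxy.
  - Rieche formylation (Cl2CHOMe, TiCl4, CH2Cl2, 0 °C) therefore goes to C5, ortho to the 6-OMe and para to the 2-OMe, giving 3-acetoxy-2,4,5-trimethoxybenzaldehyde F4.
  - K2CO3/MeOH removes the acetate and gives 5.

**Step 2.**
- Risks:
  - The aldehyde carries ortho and para donor groups and the ketone is hindered, so condensation may be slow.
  - The electron-rich phenoxide may air-oxidise in strong base.
  - Partial closure to 8 on acidification is harmless.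
- Fallback sets out from 5 and 6 and comes back at 8. Hydroxide enolate chemistry is replaced by amine (iminium/enamine) organocatalysis at near-neutral pH. Compounds 5 and 6 are heated with pyrrolidine (1 equiv) and AcOH (1 equiv) in MeOH at 65 °C. The phenols stay protonated, the aldehyde reacts as its iminium ion, and Mannich addition, elimination and amine-catalysed oxa-Michael closure give the flavanone 8. This is isolated and subjected to the conditions of step 3. No compound outside the list is made (F0).

**Further compounds**
F1 | step 1 | 1,2,4-trimethoxybenzene | COc1ccc(OC)c(OC)c1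
F2 | step 1 | 2,3,6-trimethoxyphenol | COc1ccc(OC)c(O)c1OC
F3 | step 1 | 2,3,6-trimethoxyphenyl acetate | COc1ccc(OC)c(OC(C)=O)c1OC
F4 | step 1 | 3-acetoxy-2,4,5-trimethoxybenzaldehyde | COc1cc(C=O)c(OC)c(OC(C)=O)c1OC
F0 | step 2 | none | none
F0 | step 3 | none | none
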